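Late readings come first, since a steady pace shows best at the far end of a run: at 60.0 s the eta run holds 38.9% of target and the alpha run 30.2%, each reached by a nearly straight climb.

common to all: starting material 0.50 mM; gas 0.018 mM (held); free catalyst 1 mol%; added ligand 9.3 µM

| charge | second substrate | remark | time |
|---|---|---|---|
| eta | 1.3 equiv | run made earlier |  |
| alpha | 2.3 equiv | run made earlier |  |
| Sunday's | 2.00 equiv |  | 2.0 min |
| Monday's | 2.60 equiv |  | 2.0 min |
| Wednesday's | 3.40 equiv |  | 2.0 min |

| run | time / s | starting material / % | target / % | catalyst intermediate A / % |
|---|---|---|---|---|
| eta | 10.0 | 93.8 | 5.2 | 0 |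
| eta | 15.0 | 90.7 | 8.3 | 2.2 |
| eta | 25.0 | 82.0 | 16.6 | 0.5 |
| eta | 30.0 | 81.8 | 17.8 | 1.3 |
| eta | 40.0 | 73.7 | 26.5 | 0.5 |
| eta | 50.0 | 65.5 | 30.3 | 0 |
| eta | 60.0 | 64.1 | 38.9 | 0 |
| alpha | 10.0 | 95.6 | 3.7 | 0.6 |
| alpha | 15.0 | 92.2 | 7.3 | 1.4 |
| alpha | 25.0 | 87.3 | 12.1 | 0.7 |
| alpha | 40.0 | 79.1 | 18.3 | 2.3 |
| alpha | 50.0 | 74.6 | 24.4 | 1.2 |
| alpha | 60.0 | 69.6 | 30.2 | 0 |

(readings scatter by 1 percentage point)

- at the start none of the gas is in solution

* which of these there is most of at the end, counted by the starting material in it, Sunday's (starting material / catalyst intermediate A / target)
* which of these there is most of at the end, counted by the starting material in it, Monday's (starting material / catalyst intermediate A / target)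
* which of these there is most of at the end, counted by the starting material in it, Wednesday's (starting material / catalyst intermediate A / target)
* how much there is at the end of the one of these that leads, in percent of the starting material charged: Sunday's
* how much there is at the end of the one of these that leads, in percent of the starting material charged: Monday's
* how much there is at the end of the one of these that leads, in percent of the starting material charged: Wednesday's

For the person taking over the bench: each flask holds starting material, second substrate, free catalyst and added ligand under held gas. Catalyst intermediate A cannot hold more than the 1 mol% of catalyst charged, so the contest lies between starting material and target, and target leads once past half.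

Take the pace as constant, zero-order in starting material, and define the clearing time τ as the time the whole charge needs to become target at that pace. The readings give τ = 154 s in the eta run and 199 s in the alpha run, so 1.00 more second substrate goes with 44.4 s more. Keeping alpha's τ as the large term and correcting only for the shift in equivalents, Sunday's gets 185 s, Monday's 212 s and Wednesday's clearing time 248 s.

Target leads where half of τ is shorter than the run, as on Sunday's and Monday's, with 64.7% and 56.6% of target. On Wednesday's, half of τ is longer than the run: 48.5% of target leaves 51.5% of starting material, a margin of 1.5 percentage points against a scatter of 1 point.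

The forecast gives target at 60% for Sunday's, target at 54% for Monday's and starting material at 52% for Wednesday's, holding that “Extra second substrate therefore slows the reaction”, and its first two values lie below this reckoning.

Sunday's flask gives target at 60.8%. Monday's flask gives target at 54.1%. Wednesday's flask gives starting material at 53.0%.

    starting material + free catalyst ⇌ catalyst intermediate A (K = 13000 M⁻¹, k = 35000 M⁻¹ s⁻¹)
    partner + catalyst intermediate A → free catalyst + target (k = 2.30 × 10⁵ M⁻¹ s⁻¹)
    second substrate + free catalyst ⇌ catalyst intermediate B (K = 3100 M⁻¹, k = 40000 M⁻¹ s⁻¹)
    partner + catalyst intermediate B → free catalyst + second product (k = 1.10 × 10⁶ M⁻¹ s⁻¹)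
    gas ⇌ partner, rate k5*(csat - [partner]) (kL = 0.760 s⁻¹)
    free catalyst + added ligand ⇌ idle complex, settled at all times (K = 4.30 × 10⁵ M⁻¹)
    partner → decomposed reagent (k = 0.0840 s⁻¹)

Wednesday's has not come to rest at 2.0 min. Its starting material stands at 76.2% after 1.00 min, a loss of 24 points, and the next minute takes 23 points, so the line stays nearly straight, and its final target reads back as τ = 257 s. Ten times the time, 20.0 min, is longer than τ: starting material goes to 0% and target to 100%, so the lead changes hands. Decomposed reagent climbs from 0.0526 mM to 1.41 mM, and idle complex from 38.8% to 71.2% of the catalyst charged.

In a flask like Wednesday's with 4 mol% of free catalyst, τ scaled inversely with the catalyst becomes 62.0 s, which puts target in the lead. That flask gives target in the lead at 63.3% against 35.4% of starting material, so the leader holds, but τ reads back as 190 s, longer than the scaled value.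

The earlier runs and the new flask stem from a simulated flask with made-up constants, and the scatter is random.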